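Eudesmane numbering is used throughout: ring A = C1–C5 and C10, ring B = C5–C10, C11–C13 = the isopropenyl group on C7, C14 on C10, C15 on C4.
Retrosynthesis: the C7–OOH bond is cut first (back to the 7(11)-en-8-one), then the two esters and the 3,4-diol (back to a C3=C4 alkene); ring B is then cut at C6–C7 and C8–C9 into a ring A 1,4-diiodide and methyl 3-methylbut-2-enoate; C5–C6 and the ring A bonds C1–C10 and C4–C5 are cut last.
Enabling feature: ring B is a cyclohexanone whose carbonyl C8 and α-carbon C7 lie between two CH2 groups (C6, C9) carried by the ring-fusion carbons C5 and C10. C7–C8 therefore maps onto an ester enolate (C7 nucleophile, C8 acyl), and C6/C9 onto two iodides that differ by nature (C6 ordinary primary, C9 neopentyl beside quaternary C10).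
Forward: ring A by asymmetric Robinson annulation, C6 by a [2,3] shift, ring B in one flask (enolate alkylation at C6, then samarium-mediated acyl substitution at C9), then conjugation, dihydroxylation, two acylations and photooxygenation.
Stereochemistry: C10 from the catalytic Michael step; C5 by chirality transfer from a carbinol set by Corey–Bakshi–Shibata reduction; C3/C4 by OsO4 on the α face anti to C14; C7 last, by singlet oxygen; the C7 epimers from the ring closure converge on one enone.

Key step: step 9

Assumption: the L-proline-derived sulfonamide catalyst of step 3 is taken to give the (4S)-cyclohexenone; if its sense of induction is the opposite, the D-proline-derived catalyst is used and nothing else changes.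

Step 1
Reactants: 1 2-methylpropane-1,3-diol
Product: 2 3-{[tert-butyl(dimethyl)silyl]oxy}-2-methylpropan-1-ol (racemic)
Conditions: NaH (1.0 equiv), THF, 0 °C to rt; then t-BuMe2SiCl (1.0 equiv)
Reagents that add atoms: tert-butyl(chloro)dimethylsilane, CC(C)(C)[Si](C)(C)Cl
Why: O-silylation of the sparingly soluble monosodium alkoxide (Williamson-type) should stop at one hydroxyl of the symmetric diol; the stereocentre formed is racemic and is erased in step 3.

Step 2
Reactants: 2 3-{[tert-butyl(dimethyl)silyl]oxy}-2-methylpropan-1-ol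
Product: 3 3-{[tert-butyl(dimethyl)silyl]oxy}-2-methylpropanal (racemic)
Conditions: PhI(OAc)2, cat. TEMPO, CH2Cl2, rt
Reagents that add atoms: none
Why: TEMPO-catalysed (oxoammonium) oxidation of a primary alcohol stops at the aldehyde under neutral conditions that should not eliminate the β-silyloxy group; no stereocentre of consequence is involved.

Step 3
Reactants: 3 3-{[tert-butyl(dimethyl)silyl]oxy}-2-methylpropanal, 4 pent-1-en-3-one
Product: 6 (4S)-4-({[tert-butyl(dimethyl)silyl]oxy}methyl)-2,4-dimethylcyclohex-2-en-1-one, via keto aldehyde 5 (not isolated)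
Conditions: N-[(4-dodecylphenyl)sulfonyl]-L-prolinamide (20 mol %), cat. BnNH2, 4 Å molecular sieves, ClCH2CH2Cl, rt; then cat. LiOH·H2O, i-PrOH, rt
Reagents that add atoms: none
Why: Organocatalytic asymmetric Robinson annulation: the chiral enamine of the α-branched aldehyde adds to the vinyl ketone (Michael addition) with the sulfonamide N–H guiding the acceptor to one enamine face, which sets the quaternary carbon C10, and keto aldehyde 5 then closes by aldol condensation through its only six-membered mode.

Step 4
Reactants: 6 (4S)-4-({[tert-butyl(dimethyl)silyl]oxy}methyl)-2,4-dimethylcyclohex-2-en-1-one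
Product: 7 (1S,4S)-4-({[tert-butyl(dimethyl)silyl]oxy}methyl)-2,4-dimethylcyclohex-2-en-1-ol
Conditions: (R)-2-methyl-CBS-oxazaborolidine [(3aR)-1-methyl-3,3-diphenyltetrahydro-1H,3H-pyrrolo[1,2-c][1,3,2]oxazaborole] (20 mol %), BH3·SMe2, THF, −20 °C; MeOH then aqueous work-up
Reagents that add atoms: none
Why: Corey–Bakshi–Shibata reduction: the oxazaborolidine–borane complex binds the ketone with the α-methylalkenyl arm as the large group and delivers hydride under reagent control, which should set the S carbinol centre (hydroxyl cis to the C10 methyl) whatever the remote quaternary centre prefers.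

Step 5
Reactants: 7 (1S,4S)-4-({[tert-butyl(dimethyl)silyl]oxy}methyl)-2,4-dimethylcyclohex-2-en-1-ol, 8 tributyl(iodomethyl)stannane
Product: 9 tert-butyl({(1S,4S)-1,3-dimethyl-4-[(tributylstannyl)methoxy]cyclohex-2-en-1-yl}methoxy)dimethylsilane
Conditions: KH, THF, 0 °C; then 8, rt
Reagents that add atoms: none
Why: Williamson ether synthesis of the potassium alkoxide with a primary iodide; the carbinol configuration is not touched.

Step 6
Reactants: 9 tert-butyl({(1S,4S)-1,3-dimethyl-4-[(tributylstannyl)methoxy]cyclohex-2-en-1-yl}methoxy)dimethylsilane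
Product: 11 [(1S,6S)-6-({[tert-butyl(dimethyl)silyl]oxy}methyl)-2,6-dimethylcyclohex-2-en-1-yl]methanol, via lithiomethyl ether 10 (not isolated)
Conditions: n-BuLi, THF, −78 °C; aqueous work-up
Reagents that add atoms: none
Why: Still–Wittig [2,3]-sigmatropic rearrangement: tin–lithium exchange gives the α-alkoxymethyllithium 10, which shifts suprafacially across the allyl unit so that the new C5–C6 bond forms on the face the C3–O bond occupied, setting C5 (C6 cis to the C10 methyl) and placing the alkene at C3=C4.

Step 7
Reactants: 11 [(1S,6S)-6-({[tert-butyl(dimethyl)silyl]oxy}methyl)-2,6-dimethylcyclohex-2-en-1-yl]methanol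
Product: 12 [(1S,2S)-1,3-dimethylcyclohex-3-ene-1,2-diyl]dimethanol
Conditions: Bu4NF, THF, rt
Reagents that add atoms: none
Why: Fluoride-mediated desilylation driven by the Si–F bond; no stereocentre is affected.

Step 8
Reactants: 12 [(1S,2S)-1,3-dimethylcyclohex-3-ene-1,2-diyl]dimethanol
Product: 13 (5S,6S)-5,6-bis(iodomethyl)-1,5-dimethylcyclohex-1-ene
Conditions: PPh3, I2, imidazole (3 equiv each, reagent preformed), toluene–MeCN, 0 °C to 80 °C
Reagents that add atoms: iodine, II
Why: Appel-type iodination: the excess reagent should convert both hydroxyls into alkoxyphosphonium ions before either is displaced (which suppresses cyclic ether formation), and iodide then substitutes by SN2 at C6 in the cold and at the neopentyl C9 on heating, both at CH2 carbons so no stereocentre is touched.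

Step 9
Reactants: 13 (5S,6S)-5,6-bis(iodomethyl)-1,5-dimethylcyclohex-1-ene, 14 methyl 3-methylbut-2-enoate
Product: 16 eudesma-3,11-dien-8-one (5αH; both C7 epimers), via iodo ester 15 (not isolated)
Conditions: LiN(i-Pr)2 (1.05 equiv), 14 (1.0 equiv), THF–DMPU, −78 °C; 13, −78 to 0 °C; then, same flask, SmI2 (2.5 equiv), cat. Fe(PhCOCHCOPh)3, THF, −30 °C to rt
Reagents that add atoms: none
Why: LiN(i-Pr)2 turns 14 into its lithium dienolate, whose α-carbon (C7) displaces iodide at C6 of 13 by SN2 to give 15 (C6–C7 bond); SmI2 then reduces the remaining C9–I bond through the alkyl radical to the alkylsamarium, which adds to the ester carbonyl C8 and expels methoxide (C8–C9 bond). The closest known reaction types are the deconjugative α-alkylation of 3-methylbut-2-enoate dienolates and the SmI2-promoted intramolecular nucleophilic acyl substitution (Barbier-type) of ω-iodo esters to cycloalkanones. Ring B closes by 6-exo-trig attack of C9 on the ester carbonyl. C7 is the only new stereocentre; it forms without control and both epimers are carried on because step 10 removes it, while C5 and C10 of 13 are untouched and fix the trans ring fusion. The step needs site selectivity between the two iodides, secured by the neopentyl position of C9 beside quaternary C10 (no SN2 there), and α- over γ-alkylation, secured by the lithium dienolate in THF–DMPU at −78 °C; the weakly basic alkylsamarium should acylate faster than it deprotonates the ester α-C–H.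

Step 10
Reactants: 16 eudesma-3,11-dien-8-one (both C7 epimers)
Product: 17 eudesma-3,7(11)-dien-8-one
Conditions: DBU, toluene, 80 °C
Reagents that add atoms: none
Why: Base-mediated isomerisation of the β,γ-unsaturated ketone into conjugation through the dienolate; both C7 epimers should give the same tetrasubstituted enone, so the step is stereoconvergent and creates no stereocentre.

Step 11
Reactants: 17 eudesma-3,7(11)-dien-8-one
Product: 18 cuauhtemone (3α,4α-dihydroxyeudesm-7(11)-en-8-one)
Conditions: cat. OsO4, N-methylmorpholine N-oxide, acetone–H2O, 0 °C to rt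
Reagents that add atoms: N-methylmorpholine N-oxide, C[N+]1([O-])CCOCC1; water, O
Why: Upjohn dihydroxylation: OsO4 should add to the electron-rich trisubstituted C3=C4 alkene from the α face, anti to the axial C10 methyl of the rigid trans-decalin, setting C3 and C4 (both hydroxyls α, C15 β), while the tetrasubstituted electron-poor enone alkene reacts much more slowly.

Step 12
Reactants: 18 cuauhtemone, 19 angelic acid
Product: 20 3-O-angeloylcuauhtemone
Conditions: 19, 2,4,6-trichlorobenzoyl chloride, Et3N, toluene, rt; then 18, 80 °C (no DMAP)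
Reagents that add atoms: none
Why: Yamaguchi esterification through the mixed anhydride should acylate the secondary C3 hydroxyl in preference to the tertiary C4 hydroxyl, and leaving out a nucleophilic amine catalyst keeps the Z (angelate) geometry; no stereocentre is formed.

Step 13
Reactants: 20 3-O-angeloylcuauhtemone
Product: 21 4-O-acetyl-3-O-angeloylcuauhtemone
Conditions: Ac2O, DMAP, Et3N, CH2Cl2, rt to 40 °C
Reagents that add atoms: acetic anhydride, CC(=O)OC(C)=O
Why: DMAP-catalysed acyl transfer (Steglich-type) to the remaining equatorial tertiary alcohol; no stereocentre is formed and the angelate should survive the mild conditions.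

Step 14
Reactants: 21 4-O-acetyl-3-O-angeloylcuauhtemone
Product: 22 3α-angeloyloxy-4α-acetoxy-7α-hydroperoxyeudesm-11-en-8-one (CNP0360871.1)
Conditions: O2, visible light, cat. tetraphenylporphyrin, CH2Cl2, −20 °C
Reagents that add atoms: dioxygen, O=O
Why: Schenck ene reaction of singlet oxygen with the tetrasubstituted, s-cis-locked C7=C11 alkene: oxygen should bond to C7 on the α face (axial approach), where only the isopropylidene methyl hydrogens are aligned with the π system, so a methyl hydrogen is transferred, the double bond moves to C11=C12 and C7 receives the axial α-hydroperoxide with the isopropenyl group equatorial; the electron-poor angelate alkene is far less reactive.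

Compound list
1 | 2-methylpropane-1,3-diol | CC(CO)CO | starting material
2 | 3-{[tert-butyl(dimethyl)silyl]oxy}-2-methylpropan-1-ol (racemic) | CC(CO)CO[Si](C)(C)C(C)(C)C | intermediate
3 | 3-{[tert-butyl(dimethyl)silyl]oxy}-2-methylpropanal (racemic) | CC(C=O)CO[Si](C)(C)C(C)(C)C | intermediate
4 | pent-1-en-3-one (ethyl vinyl ketone) | C=CC(=O)CC | starting material
5 | (2R)-2-({[tert-butyl(dimethyl)silyl]oxy}methyl)-2-methyl-5-oxoheptanal (keto aldehyde) | O=C[C@@](C)(CO[Si](C)(C)C(C)(C)C)CCC(=O)CC | intermediate
6 | (4S)-4-({[tert-butyl(dimethyl)silyl]oxy}methyl)-2,4-dimethylcyclohex-2-en-1-one | O=C1C(C)=C[C@@](C)(CO[Si](C)(C)C(C)(C)C)CC1 | intermediate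
7 | (1S,4S)-4-({[tert-butyl(dimethyl)silyl]oxy}methyl)-2,4-dimethylcyclohex-2-en-1-ol | O[C@@H]1C(C)=C[C@@](C)(CO[Si](C)(C)C(C)(C)C)CC1 | intermediate
8 | tributyl(iodomethyl)stannane | CCCC[Sn](CCCC)(CCCC)CI | starting material
9 | tert-butyl({(1S,4S)-1,3-dimethyl-4-[(tributylstannyl)methoxy]cyclohex-2-en-1-yl}methoxy)dimethylsilane | CCCC[Sn](CCCC)(CCCC)CO[C@@H]1C(C)=C[C@@](C)(CO[Si](C)(C)C(C)(C)C)CC1 | intermediate
10 | {[(1S,4S)-4-({[tert-butyl(dimethyl)silyl]oxy}methyl)-2,4-dimethylcyclohex-2-en-1-yl]oxy}methyllithium (lithiomethyl ether) | [Li]CO[C@@H]1C(C)=C[C@@](C)(CO[Si](C)(C)C(C)(C)C)CC1 | intermediate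
11 | [(1S,6S)-6-({[tert-butyl(dimethyl)silyl]oxy}methyl)-2,6-dimethylcyclohex-2-en-1-yl]methanol | OC[C@H]1C(C)=CCC[C@]1(C)CO[Si](C)(C)C(C)(C)C | intermediate
12 | [(1S,2S)-1,3-dimethylcyclohex-3-ene-1,2-diyl]dimethanol | OC[C@H]1C(C)=CCC[C@]1(C)CO | intermediate
13 | (5S,6S)-5,6-bis(iodomethyl)-1,5-dimethylcyclohex-1-ene | IC[C@H]1C(C)=CCC[C@]1(C)CI | intermediate
14 | methyl 3-methylbut-2-enoate | COC(=O)C=C(C)C | starting material
15 | methyl 2-{[(1S,6S)-6-(iodomethyl)-2,6-dimethylcyclohex-2-en-1-yl]methyl}-3-methylbut-3-enoate (iodo ester, both epimers at the ester α-carbon) | COC(=O)C(C[C@H]1C(C)=CCC[C@]1(C)CI)C(C)=C | intermediate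
16 | eudesma-3,11-dien-8-one, (4aR,8aR)-5,8a-dimethyl-3-(prop-1-en-2-yl)-3,4,4a,7,8,8a-hexahydronaphthalen-2(1H)-one (5αH, 10β-methyl; both C7 epimers) | C=C(C)C1C[C@@H]2[C@](C)(CCC=C2C)CC1=O | intermediate
17 | eudesma-3,7(11)-dien-8-one, (4aR,8aR)-5,8a-dimethyl-3-(propan-2-ylidene)-3,4,4a,7,8,8a-hexahydronaphthalen-2(1H)-one | CC(C)=C1C[C@@H]2[C@](C)(CCC=C2C)CC1=O | intermediate
18 | cuauhtemone (3α,4α-dihydroxyeudesm-7(11)-en-8-one; 5αH, 10β-methyl) | CC(C)=C1C[C@@H]2[C@](C)(CC[C@@H](O)[C@@]2(C)O)CC1=O | intermediate
19 | angelic acid, (Z)-2-methylbut-2-enoic acid | C/C=C(/C)C(=O)O | starting material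
20 | 3-O-angeloylcuauhtemone (3α-angeloyloxy-4α-hydroxyeudesm-7(11)-en-8-one) | CC(C)=C1C[C@@H]2[C@](C)(CC[C@@H](OC(=O)/C(C)=C\C)[C@@]2(C)O)CC1=O | intermediate
21 | 4-O-acetyl-3-O-angeloylcuauhtemone (4α-acetoxy-3α-angeloyloxyeudesm-7(11)-en-8-one) | CC(C)=C1C[C@@H]2[C@](C)(CC[C@@H](OC(=O)/C(C)=C\C)[C@@]2(C)OC(C)=O)CC1=O | intermediate
22 | 4α-acetoxy-3α-angeloyloxy-7α-hydroperoxyeudesm-11-en-8-one (CNP0360871.1) | C=C(C)[C@@]1(OO)C[C@@H]2[C@](C)(CC[C@@H](OC(=O)/C(C)=C\C)[C@@]2(C)OC(C)=O)CC1=O | target

Total step count: 14. Longest linear sequence: 14 steps (from 1 to 22).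

Steps most likely to fail

1. Step 9. Process at risk: the C9 alkylsamarium (or its radical precursor) may be lost by protonation or hydrogen abstraction before it reaches the ester, and the new ketone may be reduced further. Substitution at the β-branched C6 may also be slow, with elimination competing. Fallback: it sets out from 13 and comes back at 16. The alkylation with the dienolate of 14 is run alone and the iodo ester 15 is isolated. i-Bu2AlH (toluene, −78 °C) reduces its ester group to the aldehyde 2-{[(1S,6S)-6-(iodomethyl)-2,6-dimethylcyclohex-2-en-1-yl]methyl}-3-methylbut-3-enal F1. SmI2 in THF–HMPA at −78 °C then closes ring B by intramolecular Barbier addition of C9 to the aldehyde carbon C8, giving eudesma-3,11-dien-8-ol F2 as a mixture at C7 and C8. Dess–Martin periodinane oxidises F2 to 16. The ring closure thus becomes a carbonyl addition at the aldehyde oxidation level, run stepwise with each intermediate purified.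

2. Step 14. Process at risk: singlet oxygen may attack the β face and abstract the axial C6 hydrogen, which leads to the regioisomeric 11-hydroperoxide with a C6=C7 alkene; the electron-poor alkene may also react slowly. Fallback: it sets out from 21 and comes back at 22. Me3SiOTf and Et3N (CH2Cl2, 0 °C) convert 21 by γ-deprotonation into the 8-(trimethylsilyloxy)eudesma-7,11-diene (silyl dienol ether) F3. Photooxygenation of F3 (O2, tetraphenylporphyrin, visible light, −78 °C) is an ene reaction of an electron-rich silyl enol ether, in which oxygen bonds to the enol β-carbon C7 from the axial α face and the silyl group moves to the terminal oxygen, giving the 7α-(trimethylsilylperoxy)-8-ketone F4. Brief methanolysis (MeOH, cat. AcOH, 0 °C) frees 22.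

3. Step 3. Process at risk: the Michael addition of the α-branched aldehyde may show insufficient facial selectivity, and the enamine may lose silanol. Fallback: it sets out from 3 (with 4) and comes back at 7. A Stork enamine sequence (pyrrolidine enamine of 3, addition to 4, then AcOH–NaOAc buffer) gives the racemic enone, that is 6 together with its enantiomer (4R)-4-({[tert-butyl(dimethyl)silyl]oxy}methyl)-2,4-dimethylcyclohex-2-en-1-one F5. The reduction of step 4 with the (R)-oxazaborolidine is then applied to the racemate; being reagent-controlled, it gives 7 and its diastereomer (1S,4R)-4-({[tert-butyl(dimethyl)silyl]oxy}methyl)-2,4-dimethylcyclohex-2-en-1-ol F6, which differ as cis and trans isomers and are separated by chromatography. Compound 7 re-enters at step 5.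

Further compounds
F1 | step 9 | 2-{[(1S,6S)-6-(iodomethyl)-2,6-dimethylcyclohex-2-en-1-yl]methyl}-3-methylbut-3-enal (both epimers at the aldehyde α-carbon) | O=CC(C[C@H]1C(C)=CCC[C@]1(C)CI)C(C)=C
F2 | step 9 | eudesma-3,11-dien-8-ol (5αH; mixture at C7 and C8) | C=C(C)C1C[C@@H]2[C@](C)(CCC=C2C)CC1O
F3 | step 14 | 4α-acetoxy-3α-angeloyloxy-8-(trimethylsilyloxy)eudesma-7,11-diene (silyl dienol ether) | C=C(C)C=1C[C@@H]2[C@](C)(CC[C@@H](OC(=O)/C(C)=C\C)[C@@]2(C)OC(C)=O)CC=1O[Si](C)(C)C
F4 | step 14 | 4α-acetoxy-3α-angeloyloxy-7α-(trimethylsilylperoxy)eudesm-11-en-8-one | C=C(C)[C@@]1(OO[Si](C)(C)C)C[C@@H]2[C@](C)(CC[C@@H](OC(=O)/C(C)=C\C)[C@@]2(C)OC(C)=O)CC1=O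
F5 | step 3 | (4R)-4-({[tert-butyl(dimethyl)silyl]oxy}methyl)-2,4-dimethylcyclohex-2-en-1-one | O=C1C(C)=C[C@](C)(CO[Si](C)(C)C(C)(C)C)CC1
F6 | step 3 | (1S,4R)-4-({[tert-butyl(dimethyl)silyl]oxy}methyl)-2,4-dimethylcyclohex-2-en-1-ol | O[C@@H]1C(C)=C[C@](C)(CO[Si](C)(C)C(C)(C)C)CC1
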